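**Remark on the chemistry (assumption):** hexadeca-1,15-diyne is taken not to be a stock chemical and is made in step 1; compounds 1, 2, 5 and 6 are taken as purchasable. Ring A is the ring with one hydroxyl, ring B the ring with two.

**Numbering used throughout:** 1 1,12-dibromododecane; 2 lithium acetylide ethylenediamine complex; 3 14-bromotetradec-1-yne (in-flask intermediate); 4 hexadeca-1,15-diyne; 5 5-iodovanillin; 6 (3-bromo-5-methoxyphenyl)boronic acid; 7 iodo/bromo diaryl ether aldehyde; 8 open-chain diyne aldehyde (cyclization substrate); 9 macrocyclic diyne aldehyde; 10 macrocyclic aryl formate (in-flask intermediate); 11 macrocyclic diyne phenol; 12 saturated macrocyclic phenol dimethyl ether; 13 Grevirobstol B.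

## Analysis of the target

Compound 13 is a cyclophane in which two benzene rings are bridged twice, once by an ether oxygen and once by an unbranched chain of sixteen methylene groups. Ring A carries OH at C1, the chain at C3 and the ether oxygen at C5, all mutually meta. Ring B carries the ether oxygen at C1, OH at C2 and C4 and the chain at C6, so the oxygen bridge on ring B is flanked on both sides. The macrocycle runs through C6 and C1 of ring B, the oxygen, C5, C4 and C3 of ring A and the sixteen chain carbons, 22 atoms in all. There is no stereocentre, and a tether of this length should let both rings rotate freely, so nothing stereochemical has to be set. The delicate functionality is the phenol array: the C4 hydroxyl of ring B is para to the ether oxygen, which makes that ring an easily oxidised hydroquinone monoether, so the hydroxyls are best carried masked until late. The difficulties are the entropically costly closure of a large, featureless ring and the doubly ortho-substituted diaryl ether. The strategy rests on the fact that both chain termini sit on aromatic carbons, C6 of ring B and C3 of ring A. Each can therefore be made as an aryl–alkynyl bond from an aryl halide, and one symmetrical C16 diyne can supply the whole chain, bridging an aryl iodide first and an aryl bromide second.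

## Retrosynthetic reasoning

**13 to 12.** The two O–CH3 bonds (ring A C1, ring B C2) are cut last. Methyl ethers are the smallest masks that survive copper, palladium, peracid and hydrogenation, and a Lewis-acidic ether cleavage removes both at once without touching the diaryl ether, whose two C–O bonds are on sp2 carbon.

**12 to 11.** The sixteen methylene groups are traced back to a chain with a triple bond at each end (C1–C2 and C15–C16 of the chain). The forward step is an exhaustive hydrogenation that only adds hydrogen. It is placed after the formyl group has gone, because a benzaldehyde is at risk over palladium under hydrogen.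

**11 to 9.** The C4 hydroxyl of ring B is traced back to a formyl group: the C4–O bond replaces a C4–C bond by peracid oxidation with aryl migration, then cleavage of the formate 10. The aldehyde is not an extra burden. It comes with the ring B building block, it keeps ring B electron-poor during the copper and palladium steps, and the para ether oxygen makes the aryl group the migrating one.

**9 to 8 (ring opening).** The macrocycle is opened at the C3(ring A)–C(sp) bond. The diaryl ether is not chosen because its oxygen is the most hindered atom of the ring. A cut inside the chain would require two different chain pieces. The C6(ring B)–C(sp) bond is reserved for the intermolecular coupling, where two halides compete and the faster-reacting iodide must decide the site. In the ring closure only the bromide is left, so its lower reactivity costs no selectivity and is offset by a stronger palladium catalyst. The forward reaction has to favour ring closure over chain growth and must avoid oxidative alkyne dimerization, hence dilution and no copper.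

**8 to 7 and 4.** The C6(ring B)–C(sp) bond is cut. Forward, palladium/copper alkynylation at room temperature discriminates iodide from bromide by oxidative addition rate. Because 4 is symmetrical it needs no protecting group and is simply used in excess.

**7 to 5 and 6.** The C5(ring A)–O bond is cut. The oxygen is kept from the phenol of 5, and ring A arrives as the arylboronic acid 6 in a copper-mediated oxidative coupling at room temperature. Both carbon–halogen bonds survive, which neither an Ullmann coupling nor a nucleophilic aromatic substitution on these rings would guarantee.

**4 to 1 and 2.** Two C(sp3)–C(sp) bonds are cut. Twofold alkylation of the acetylide 2 by the dibromide 1 (through 3) gives the C16 diyne in one operation.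

## Alternatives that were turned down

**Alternative 1:** Ring B is dismantled at C1–C6 and C2–C3, leaving the ether oxygen on a malonate carbon. In the forward key step dimethyl 2-{3-methoxy-5-[(17E)-19-oxoicos-17-en-1-yl]phenoxy}propanedioate (A1) is treated with sodium methoxide in methanol at high dilution. Conjugate addition of the aryloxymalonate anion to the enone closes the 22-membered ring, and a Claisen condensation of the methyl ketone enolate onto one ester closes ring B, giving the macrocyclic methyl 1-aryloxy-6-alkyl-2,4-dioxocyclohexane-1-carboxylate (A2).
- In favour: no transition metal is needed, two rings form in one flask, and the 1,3-dioxygenation of ring B arises directly from the dione.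
- Against: the ring-closing event is a reversible Michael addition of a hindered, weakly nucleophilic carbanion that must create a quaternary carbon across 22 atoms. The enone can meanwhile add methoxide, deconjugate or condense with itself.
- Against: A2 is still two oxidation-level corrections away from an arene (loss of the ester, then dehydrogenation of the dione next to an electron-rich ring), and A1 needs a long chain-building sequence.
- Comparison: Alternative 1 is stronger in that it avoids palladium and builds the oxygen pattern de novo. The chosen route instead buys both rings with their oxygens in place, reaches its cyclization substrate in three steps, and has a redox-simple three-step tail.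

**Alternative 2:** The macrocycle is cut at the O–C5(ring A) bond, with ring A held as a cyclohexenone. Forward, the phenoxide of 3-chloro-5-[16-(2-hydroxy-3,5-dimethoxyphenyl)hexadecyl]cyclohex-2-en-1-one (A3; racemate) is formed with Cs2CO3 at high dilution. It adds to the β-carbon and expels chloride, giving the macrocyclic 3-aryloxy-5-alkylcyclohex-2-enone (A4; racemate).
- In favour: the addition–elimination is polar and irreversible, needs no catalyst that could die at millimolar concentration, and cannot homocouple. On the ring closure alone it is at least as safe as a palladium-catalysed one.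
- Against: the nucleophilic oxygen is flanked by a methoxy group and the chain, so the ring is closed at the most hindered bond.
- Against: A3 needs a cyclohexane-1,3-dione unit built at the end of a C16 chain, and a stereocentre is made only to be erased.
- Against: A4 must be dehydrogenated to the phenol under oxidising conditions in the presence of the electron-rich ring B.
- Comparison: the chosen route forms the hindered ether early and intermolecularly, where an excess of one partner can be spent, and keeps both rings aromatic throughout.

**Alternative 3:** Ring A is dismantled at C3–C4 and C1–C2 by a retro-Diels–Alder cut. Forward, methyl 19-[3,5-dimethoxy-2-({4-methoxy-4-[(trimethylsilyl)oxy]buta-1,3-dien-2-yl}oxy)phenyl]nonadec-2-ynoate (A5) is heated in toluene at high dilution. The diene CH2 terminus bonds to the ynoate β-carbon and the acetal carbon to the α-carbon, and acidic work-up with loss of methanol gives the macrocyclic methyl salicylate (A6).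
- In favour: the regiochemistry is electronically matched, aromatization needs no oxidant, and ring A is made with its oxygens in place.
- Against: A5 combines a hydrolytically fragile silyl ketene acetal with an electrophilic ynoate in one molecule. The diene must be generated by strong base in the presence of that acceptor, or the ynoate must be installed afterwards on a diene that will not tolerate it.
- Against: a 22-membered intramolecular cycloaddition has almost no entropic help, so long heating is needed, during which the diene decomposes.
- Against: A6 carries a superfluous ester between the hydroxyl and the chain, and its hydrolysis and decarboxylation add steps.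
- Comparison: Alternative 3 is the more elegant arene construction. The chosen route offers stable, characterisable intermediates and a ring closure of a well-understood catalytic type.

Key step: step 4

## Route

**Step 1**
Reactants: 1 1,12-dibromododecane; 2 lithium acetylide ethylenediamine complex
Product: 4 hexadeca-1,15-diyne, via 14-bromotetradec-1-yne 3 (not isolated)
Conditions: 2 (3 equiv), DMSO, 10 °C → rt
Reagents that add atoms: none
Why: Twofold SN2 alkylation of an acetylide by a primary dibromide in a dipolar aprotic solvent; the second displacement on 3 is as easy as the first and the terminal alkynes do not isomerize at room temperature.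

**Step 2**
Reactants: 5 5-iodovanillin (4-hydroxy-3-iodo-5-methoxybenzaldehyde); 6 (3-bromo-5-methoxyphenyl)boronic acid
Product: 7 4-(3-bromo-5-methoxyphenoxy)-3-iodo-5-methoxybenzaldehyde
Conditions: 6 (2 equiv), Cu(OAc)2 (1 equiv), pyridine (5 equiv), 4 Å MS, CH2Cl2, dry air, rt
Reagents that add atoms: none
Why: Chan–Lam oxidative O-arylation, a reaction type that accepts ortho,ortho'-disubstituted and ortho-halogenated phenols; oxygen is the terminal oxidant and returns copper to the divalent state, and at room temperature neither the C–I nor the C–Br bond is attacked by copper.

**Step 3**
Reactants: 7 4-(3-bromo-5-methoxyphenoxy)-3-iodo-5-methoxybenzaldehyde; 4 hexadeca-1,15-diyne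
Product: 8 4-(3-bromo-5-methoxyphenoxy)-3-(hexadeca-1,15-diyn-1-yl)-5-methoxybenzaldehyde
Conditions: 4 (5 equiv, excess recovered), Pd(PPh3)2Cl2 (3 mol %), CuI (5 mol %), Et3N/THF (degassed), rt
Reagents that add atoms: none
Why: Sonogashira coupling; at room temperature oxidative addition occurs at the aryl iodide (further activated by the meta formyl group) and not at the aryl bromide, and the excess of symmetrical diyne suppresses arylation at both ends of one chain.

**Step 4**
Reactants: 8 4-(3-bromo-5-methoxyphenoxy)-3-(hexadeca-1,15-diyn-1-yl)-5-methoxybenzaldehyde
Product: 9 22-membered macrocyclic diyne aldehyde: ring A (C1 OMe, C5 ether O) and ring B (C1 ether O, C2 OMe, C4 CHO) joined by the ether oxygen and by a hexadeca-1,15-diyne-1,16-diyl chain from C6 of ring B to C3 of ring A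
Conditions: Pd(OAc)2 (10 mol %), XPhos (30 mol %), Cs2CO3 (3 equiv), MeCN, 80 °C; 8 added in THF by syringe pump over 12 h (final ca. 1 mM)
Reagents that add atoms: none
Why: Copper-free Sonogashira alkynylation run intramolecularly: zerovalent palladium, formed in situ from Pd(OAc)2 and XPhos, inserts into the only remaining carbon–halogen bond (C3–Br of ring A), the terminal alkyne binds to the divalent arylpalladium bromide and is deprotonated there by carbonate, and reductive elimination forms the C3(ring A)–C(sp) bond. The closest known reaction type is the Sonogashira macrocyclization of an ω-alkynyl aryl halide, here with a bulky biarylphosphine catalyst of the kind established for copper-free coupling of aryl bromides with Cs2CO3 in MeCN. The 22-membered ring is closed end-to-end by this C(sp2)–C(sp) cross-coupling; twelve methylene groups between the two rigid aryl–alkyne units should leave the ring essentially strain-free. No stereocentre is created. The selectivity needed is ring closure over chain growth, which slow addition secures by keeping the stationary concentration of 8 far below the final 1 mM. Leaving out copper removes the oxidative alkyne–alkyne coupling that long reaction times at high dilution would otherwise favour. Carbopalladation of the internal alkyne is not a threat, because palladium sits meta to the ether oxygen on ring A and could reach that alkyne only through a prohibitively strained meta-bridged seven-membered ring. The aldehyde, methyl ethers and diaryl ether are spectators under carbonate.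

**Step 5**
Reactants: 9 macrocyclic diyne aldehyde
Product: 11 macrocyclic diyne phenol (as 9 but with OH in place of CHO at C4 of ring B), via macrocyclic aryl formate 10 (not isolated)
Conditions: mCPBA (1.3 equiv), CH2Cl2, 0 °C → rt; aq. Na2S2O3/NaHCO3 wash; crude 10, Et3N (cat.), MeOH, rt
Reagents that add atoms: mCPBA, O=C(OO)c1cccc(Cl)c1
Why: Baeyer–Villiger oxidation of an aryl aldehyde whose para aryloxy group makes the aryl ring migrate in preference to hydride, then methanolysis of the labile aryl formate; aryl alkynes react with peracids far more slowly than this aldehyde.

**Step 6**
Reactants: 11 macrocyclic diyne phenol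
Product: 12 saturated macrocycle: ring A (C1 OMe, C5 ether O) and ring B (C1 ether O, C2 OMe, C4 OH) joined by the ether oxygen and a hexadecane-1,16-diyl chain from C6 of ring B to C3 of ring A
Conditions: H2 (1 atm), Pd/C (10 %), EtOAc/MeOH, rt
Reagents that add atoms: none
Why: Catalytic hydrogenation of both triple bonds to methylene groups; phenol, aryl methyl ethers and the diaryl ether are inert, and no halogen or carbonyl remains.

**Step 7**
Reactants: 12 saturated macrocyclic phenol dimethyl ether
Product: 13 Grevirobstol B
Conditions: BBr3 (6 equiv), CH2Cl2, −78 °C → rt; then H2O
Reagents that add atoms: none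
Why: Lewis-acid cleavage of aryl methyl ethers (bromide attacks the methyl carbon of the boron-complexed ether); the diaryl ether offers no sp3 carbon for this displacement and stays intact.

## Compound list

1 | 1,12-dibromododecane | BrCCCCCCCCCCCCBr | starting material
2 | lithium acetylide ethylenediamine complex | [Li]C#C.NCCN | starting material
3 | 14-bromotetradec-1-yne | C#CCCCCCCCCCCCCBr | intermediate
4 | hexadeca-1,15-diyne | C#CCCCCCCCCCCCCC#C | intermediate
5 | 5-iodovanillin (4-hydroxy-3-iodo-5-methoxybenzaldehyde) | COc1cc(C=O)cc(I)c1O | starting material
6 | (3-bromo-5-methoxyphenyl)boronic acid | COc1cc(Br)cc(B(O)O)c1 | starting material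
7 | 4-(3-bromo-5-methoxyphenoxy)-3-iodo-5-methoxybenzaldehyde | COc1cc(C=O)cc(I)c1Oc1cc(Br)cc(OC)c1 | intermediate
8 | 4-(3-bromo-5-methoxyphenoxy)-3-(hexadeca-1,15-diyn-1-yl)-5-methoxybenzaldehyde | C#CCCCCCCCCCCCCC#Cc1cc(C=O)cc(OC)c1Oc1cc(Br)cc(OC)c1 | intermediate
9 | macrocyclic diyne aldehyde (22-membered; ring B C4 CHO, both phenols as methyl ethers) | COc1cc2cc(c1)Oc1c(OC)cc(C=O)cc1C#CCCCCCCCCCCCCC#C2 | intermediate
10 | macrocyclic diyne aryl formate (ring B C4 OCHO) | COc1cc2cc(c1)Oc1c(OC)cc(OC=O)cc1C#CCCCCCCCCCCCCC#C2 | intermediate
11 | macrocyclic diyne phenol (ring B C4 OH) | COc1cc2cc(c1)Oc1c(OC)cc(O)cc1C#CCCCCCCCCCCCCC#C2 | intermediate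
12 | saturated macrocyclic phenol dimethyl ether | COc1cc2cc(c1)Oc1c(OC)cc(O)cc1CCCCCCCCCCCCCCCC2 | intermediate
13 | Grevirobstol B | Oc1cc2cc(c1)Oc1c(O)cc(O)cc1CCCCCCCCCCCCCCCC2 | target

## Step count and risk

Total step count: 7. Longest linear sequence: 6 steps (steps 2 to 7 from 5, or steps 1 and 3 to 7 from 1).

**Step 4 (key step).**
- Risk: intermolecular coupling may outrun ring closure and give cyclodimer and oligomers. The catalyst may also deposit as palladium metal during the long addition at millimolar concentration, so oxidative addition into the aryl bromide stalls.
- Fallback: sets out from 7 and rejoins at 12; it closes the ring inside the chain by olefin metathesis instead. Compound 7 is oxidised with mCPBA to 4-(3-bromo-5-methoxyphenoxy)-3-iodo-5-methoxyphenyl formate F1, which Et3N in MeOH cleaves to 4-(3-bromo-5-methoxyphenoxy)-3-iodo-5-methoxyphenol F2. Commercial nona-1,8-diene, in excess, is hydroborated with 9-borabicyclo[3.3.1]nonane to 9-(non-8-en-1-yl)-9-borabicyclo[3.3.1]nonane F3. A twofold B-alkyl Suzuki–Miyaura coupling of F2 with F3 at both halides (Pd(dppf)Cl2, Cs2CO3, DMF/THF/H2O, 60 °C) gives 3-methoxy-4-[3-methoxy-5-(non-8-en-1-yl)phenoxy]-5-(non-8-en-1-yl)phenol F4. Ring-closing metathesis with the second-generation Grubbs catalyst (CH2Cl2, 40 °C, 1 mM) releases ethene and gives the 22-membered macrocyclic alkene phenol F5 as an E/Z mixture. Hydrogenation over Pd/C then gives 12.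

**Step 2.**
- Risk: C–O bond formation at a doubly ortho-substituted, electron-poor phenol may be slow, so that protodeboronation and oxidative self-coupling of the boronic acid use up the aryl donor.
- Fallback: sets out from 5 and rejoins at 7; it is a metal-free arylation with a trivalent iodine reagent. Commercial 1-bromo-3-iodo-5-methoxybenzene is oxidised with mCPBA and TsOH·H2O in MeCN and trapped with 1,3,5-trimethoxybenzene to give (3-bromo-5-methoxyphenyl)(2,4,6-trimethoxyphenyl)iodonium 4-methylbenzenesulfonate F6. Compound 5 and F6 with K2CO3 in MeCN at 40–60 °C should give 7, the trimethoxyphenyl group acting as the ligand that is not transferred.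

**Step 3.**
- Risk: both ends of the diyne may be arylated, copper may mediate oxidative alkyne dimerization, and iodide/bromide selectivity may erode if the hindered iodide needs heating.
- Fallback: sets out from 4 and 7 and rejoins at 8; one alkyne terminus is blocked with a polar silyl group. Compound 4 is deprotonated once (EtMgBr, 1 equiv, THF) and silylated with (3-cyanopropyl)dimethylsilyl chloride to give 4-[(hexadeca-1,15-diyn-1-yl)dimethylsilyl]butanenitrile F7, which the nitrile makes easy to separate from unreacted and doubly silylated diyne. Sonogashira coupling of F7 with 7 under the step 3 conditions gives 4-(3-bromo-5-methoxyphenoxy)-3-{16-[(3-cyanopropyl)dimethylsilyl]hexadeca-1,15-diyn-1-yl}-5-methoxybenzaldehyde F8. K2CO3 in MeOH/THF removes the silyl group to give 8.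

**Step 5.**
- Risk: oxygen transfer from the peracid to the triple bonds, hydride instead of aryl migration in the tetrahedral peracid adduct, and further oxidation of the electron-rich ring once the phenol is free.
- Fallback: sets out from 9 and rejoins at 12; the order of events is changed so that no alkyne meets the peracid. Compound 9 is hydrogenated over Pd/C poisoned with Ph2S (H2, EtOAc), conditions that reduce alkynes but spare aryl aldehydes, to give the saturated macrocyclic aldehyde F9. mCPBA converts F9 into the saturated macrocyclic aryl formate F10, and Et3N in MeOH gives 12.

## Further compounds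

F1 | step 4 | 4-(3-bromo-5-methoxyphenoxy)-3-iodo-5-methoxyphenyl formate | COc1cc(OC=O)cc(I)c1Oc1cc(Br)cc(OC)c1
F2 | step 4 | 4-(3-bromo-5-methoxyphenoxy)-3-iodo-5-methoxyphenol | COc1cc(O)cc(I)c1Oc1cc(Br)cc(OC)c1
F3 | step 4 | 9-(non-8-en-1-yl)-9-borabicyclo[3.3.1]nonane | C=CCCCCCCCB1C2CCCC1CCC2
F4 | step 4 | 3-methoxy-4-[3-methoxy-5-(non-8-en-1-yl)phenoxy]-5-(non-8-en-1-yl)phenol | C=CCCCCCCCc1cc(O)cc(OC)c1Oc1cc(CCCCCCCC=C)cc(OC)c1
F5 | step 4 | 22-membered macrocyclic alkene phenol (E/Z mixture; ring B C4 OH, chain double bond between chain C8 and C9) | COc1cc2cc(c1)Oc1c(OC)cc(O)cc1CCCCCCCC=CCCCCCCC2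
F6 | step 2 | (3-bromo-5-methoxyphenyl)(2,4,6-trimethoxyphenyl)iodonium 4-methylbenzenesulfonate | COc1cc(Br)cc([I+]c2c(OC)cc(OC)cc2OC)c1.Cc1ccc(cc1)S(=O)(=O)[O-]
F7 | step 3 | 4-[(hexadeca-1,15-diyn-1-yl)dimethylsilyl]butanenitrile | C#CCCCCCCCCCCCCC#C[Si](C)(C)CCCC#N
F8 | step 3 | 4-(3-bromo-5-methoxyphenoxy)-3-{16-[(3-cyanopropyl)dimethylsilyl]hexadeca-1,15-diyn-1-yl}-5-methoxybenzaldehyde | N#CCCC[Si](C)(C)C#CCCCCCCCCCCCCC#Cc1cc(C=O)cc(OC)c1Oc1cc(Br)cc(OC)c1
F9 | step 5 | saturated macrocyclic aldehyde (ring B C4 CHO, hexadecane-1,16-diyl chain) | COc1cc2cc(c1)Oc1c(OC)cc(C=O)cc1CCCCCCCCCCCCCCCC2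
F10 | step 5 | saturated macrocyclic aryl formate (ring B C4 OCHO) | COc1cc2cc(c1)Oc1c(OC)cc(OC=O)cc1CCCCCCCCCCCCCCCC2
A1 | alternative 1 | dimethyl 2-{3-methoxy-5-[(17E)-19-oxoicos-17-en-1-yl]phenoxy}propanedioate | COC(=O)C(Oc1cc(OC)cc(CCCCCCCCCCCCCCCC/C=C/C(C)=O)c1)C(=O)OC
A2 | alternative 1 | macrocyclic methyl 1-aryloxy-6-alkyl-2,4-dioxocyclohexane-1-carboxylate (mixture of diastereomers) | COc1cc2cc(c1)OC1(C(=O)OC)C(=O)CC(=O)CC1CCCCCCCCCCCCCCCC2
A3 | alternative 2 | 3-chloro-5-[16-(2-hydroxy-3,5-dimethoxyphenyl)hexadecyl]cyclohex-2-en-1-one (racemate) | O=C1C=C(Cl)CC(C1)CCCCCCCCCCCCCCCCc1cc(OC)cc(OC)c1O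
A4 | alternative 2 | macrocyclic 3-aryloxy-5-alkylcyclohex-2-enone (racemate) | O=C1C=C2CC(C1)CCCCCCCCCCCCCCCCc1cc(OC)cc(OC)c1O2
A5 | alternative 3 | methyl 19-[3,5-dimethoxy-2-({4-methoxy-4-[(trimethylsilyl)oxy]buta-1,3-dien-2-yl}oxy)phenyl]nonadec-2-ynoate | C=C(Oc1c(OC)cc(OC)cc1CCCCCCCCCCCCCCCCC#CC(=O)OC)C=C(OC)O[Si](C)(C)C
A6 | alternative 3 | macrocyclic methyl salicylate (ring A C1 OH, C2 CO2Me; ring B dimethyl ether) | COC(=O)c1c(O)cc2cc1CCCCCCCCCCCCCCCCc1cc(OC)cc(OC)c1O2
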